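Everything rests on cutting ring A (the benzoic acid) at two neighbouring carbons: the diaryl ether bond at C6 and the carboxyl bond at C1. With the methoxy group at C2, these bonds map onto the two ends of a 3-methoxybenzyne, which accepts a nucleophile at the carbon remote from the methoxy group and an electrophile at the near one. In one operation the ring B phenoxide adds at C6 and the carbanion left at C1 is carboxylated by CO2. The aryne precursor is an ortho-silyl aryl triflate of ring A carrying the (S)-carbinol as a silyl ether; ring B enters with its aldehyde masked as a dioxolane and its second phenol benzylated.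

Key step: step 13

Remark on numbering: ring A is the benzoic acid ring with C1 carboxyl, C2 methoxy, C3 carbinol chain and C6 ether oxygen; ring B is the ring that carries the formyl group.

Step 1
Reactants: 1 4-hydroxy-2-methoxybenzaldehyde
Product: 2 4-formyl-3-methoxyphenyl N,N-diethylcarbamate
Conditions: ClC(O)NEt2, K2CO3, MeCN, reflux
Reagents that add atoms: diethylcarbamoyl chloride, CCN(CC)C(=O)Cl
Why: O-carbamoylation of the phenoxide is fast and chemoselective, and the N,N-diethylcarbamate protects the phenol now and later serves as the director for ortho-metalation.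

Step 2
Reactants: 2 4-formyl-3-methoxyphenyl N,N-diethylcarbamate; 3 isobutylmagnesium bromide
Product: 4 rac-4-(1-hydroxy-3-methylbutyl)-3-methoxyphenyl N,N-diethylcarbamate
Conditions: THF, −78 → 0 °C
Reagents that add atoms: none
Why: Grignard addition to the aldehyde at low temperature is much faster than attack on the tertiary carbamate, so the racemic secondary carbinol should be the only product.

Step 3
Reactants: 4 rac-4-(1-hydroxy-3-methylbutyl)-3-methoxyphenyl N,N-diethylcarbamate
Product: 5 3-methoxy-4-(3-methylbutanoyl)phenyl N,N-diethylcarbamate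
Conditions: Dess–Martin periodinane, CH2Cl2, rt
Reagents that add atoms: none
Why: Dess–Martin oxidation of a secondary benzylic alcohol to the aryl ketone is mild, leaves the carbamate alone and removes the uncontrolled centre so that it can be reset under catalyst control.

Step 4
Reactants: 5 3-methoxy-4-(3-methylbutanoyl)phenyl N,N-diethylcarbamate
Product: 6 4-[(1S)-1-hydroxy-3-methylbutyl]-3-methoxyphenyl N,N-diethylcarbamate
Conditions: (R)-2-methyl-CBS-oxazaborolidine (10 mol%), BH3·SMe2, THF, −20 °C; then H2O
Reagents that add atoms: none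
Why: Corey–Bakshi–Shibata reduction, in which borane held on the (R)-oxazaborolidine delivers hydride to the ketone face that keeps the large aryl group away from the catalyst, which for aryl larger than CH2CHMe2 should give the (S)-carbinol.

Step 5
Reactants: 6 4-[(1S)-1-hydroxy-3-methylbutyl]-3-methoxyphenyl N,N-diethylcarbamate
Product: 7 3-methoxy-4-[(1S)-3-methyl-1-(triisopropylsilyloxy)butyl]phenyl N,N-diethylcarbamate
Conditions: TIPSOTf, 2,6-lutidine, CH2Cl2, 0 °C → rt
Reagents that add atoms: triisopropylsilyl trifluoromethanesulfonate, CC(C)[Si](C(C)C)(C(C)C)OS(=O)(=O)C(F)(F)F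
Why: O-silylation with a silyl triflate and a hindered pyridine base does not touch the C–O bond of the stereocentre, and the bulky silyl ether should withstand the organolithium, hydride and fluoride salts used later.

Step 6
Reactants: 7 3-methoxy-4-[(1S)-3-methyl-1-(triisopropylsilyloxy)butyl]phenyl N,N-diethylcarbamate
Product: 9 3-methoxy-4-[(1S)-3-methyl-1-(triisopropylsilyloxy)butyl]-2-(trimethylsilyl)phenyl N,N-diethylcarbamate, via C2 aryllithium 8 (not isolated)
Conditions: s-BuLi, TMEDA, THF, −78 °C; then TMSCl, −78 °C → rt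
Reagents that add atoms: chlorotrimethylsilane, C[Si](C)(C)Cl
Why: Directed ortho-metalation, in which the ring carbon between the carbamate and the methoxy group is the kinetically most acidic site because both oxygen directors act on it, and the aryllithium is silylated at −78 °C before an anionic Fries shift can begin.

Step 7
Reactants: 9 3-methoxy-4-[(1S)-3-methyl-1-(triisopropylsilyloxy)butyl]-2-(trimethylsilyl)phenyl N,N-diethylcarbamate
Product: 10 3-methoxy-4-[(1S)-3-methyl-1-(triisopropylsilyloxy)butyl]-2-(trimethylsilyl)phenol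
Conditions: LiAlH4, THF, 0 °C → reflux; Na2SO4·10H2O quench
Reagents that add atoms: none
Why: Hydride reduction of an aryl N,N-dialkylcarbamate releases the phenoxide, the aryl–silicon bond and the alkyl silyl ether are inert to LiAlH4, and the neutral quench avoids protodesilylation.

Step 8
Reactants: 10 3-methoxy-4-[(1S)-3-methyl-1-(triisopropylsilyloxy)butyl]-2-(trimethylsilyl)phenol
Product: 11 3-methoxy-4-[(1S)-3-methyl-1-(triisopropylsilyloxy)butyl]-2-(trimethylsilyl)phenyl trifluoromethanesulfonate
Conditions: Tf2O, pyridine, CH2Cl2, 0 °C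
Reagents that add atoms: trifluoromethanesulfonic anhydride, FC(F)(F)S(=O)(=O)OS(=O)(=O)C(F)(F)F
Why: O-sulfonylation of an ortho-silyl phenol with triflic anhydride and pyridine is the standard closing step in the preparation of ortho-silylaryl triflates.

Step 9
Reactants: 12 2-methoxy-4-methylphenol (creosol)
Product: 13 2-hydroxy-3-methoxy-5-methylbenzaldehyde
Conditions: MgCl2, Et3N, (CH2O)n, MeCN, reflux; dilute HCl work-up
Reagents that add atoms: paraformaldehyde (formaldehyde), C=O
Why: Casnati–Skattebøl ortho-formylation, in which the magnesium phenoxide directs hydroxymethylation to the only free ortho carbon and a second formaldehyde oxidises the benzylic alkoxide to the aldehyde.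

Step 10
Reactants: 13 2-hydroxy-3-methoxy-5-methylbenzaldehyde
Product: 14 2,3-dihydroxy-5-methylbenzaldehyde
Conditions: BBr3, CH2Cl2, −78 °C → rt; then H2O
Reagents that add atoms: none
Why: Lewis-acid cleavage of the aryl methyl ether with BBr3 is well established for ortho-vanillin-type aldehydes, and the aldehyde is returned on aqueous work-up.

Step 11
Reactants: 14 2,3-dihydroxy-5-methylbenzaldehyde
Product: 16 3-(benzyloxy)-2-hydroxy-5-methylbenzaldehyde, via disodium catecholate 15 (not isolated)
Conditions: NaH (2.2 equiv), DMSO, rt; then BnBr (1.0 equiv), rt; dilute HCl work-up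
Reagents that add atoms: benzyl bromide, BrCc1ccccc1
Why: Williamson etherification of the dianion, in which the 2-oxide is conjugated with and chelated to the formyl group and is therefore the weaker nucleophile, so one equivalent of benzyl bromide should alkylate the 3-oxide.

Step 12
Reactants: 16 3-(benzyloxy)-2-hydroxy-5-methylbenzaldehyde
Product: 17 2-(benzyloxy)-6-(1,3-dioxolan-2-yl)-4-methylphenol
Conditions: HOCH2CH2OH, p-TsOH·H2O (cat.), toluene, reflux (Dean–Stark); Et3N quench
Reagents that add atoms: ethylene glycol, OCCO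
Why: Acid-catalysed acetalisation with azeotropic removal of water converts the aldehyde into the 1,3-dioxolane, which removes the only electrophile that the aryl anion of the next step could reach within the molecule.

Step 13
Reactants: 11 3-methoxy-4-[(1S)-3-methyl-1-(triisopropylsilyloxy)butyl]-2-(trimethylsilyl)phenyl trifluoromethanesulfonate; 17 2-(benzyloxy)-6-(1,3-dioxolan-2-yl)-4-methylphenol; 18 carbon dioxide
Product: 22 6-[2-(benzyloxy)-6-(1,3-dioxolan-2-yl)-4-methylphenoxy]-2-methoxy-3-[(1S)-3-methyl-1-(triisopropylsilyloxy)butyl]benzoic acid, via potassium phenoxide 19 (not isolated), via aryne 20 (not isolated), via C1 aryl anion 21 (not isolated)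
Conditions: 17 (1.5 equiv), KH (1.4 equiv), THF, 0 °C; then CO2 (1 atm), KF (3 equiv), 18-crown-6 (3 equiv), slow addition of 11, THF, 0 °C → rt; aq. KH2PO4 work-up
Reagents that add atoms: none
Why: Proposed new method: fluoride attacks the C1 silicon and expels the C6 triflate to give aryne 20 (C1≡C6), the preformed phenoxide 19 adds to C6, and the C1 carbanion 21 so formed is captured by CO2, which makes the C6–O ether bond and the C1–carboxyl bond in one flask. The closest known reaction type is the fluoride-triggered three-component union of arynes, amines and CO2 that gives anthranilic acids, combined with the known O-arylation of hindered phenols by arynes; the oxygen nucleophile is the untested element. The selectivity required is regiochemical: the C2 methoxy group, through its inductive pull and the distortion it imposes on the aryne, should send the nucleophile to the remote carbon C6 and leave the charge at C1, where the adjacent oxygen stabilises it. No ring is closed and no stereocentre is created; the (S)-silyl ether is remote and should be inert to fluoride salts at this temperature. Deprotonation with KH removes every O–H that could protonate 21, THF replaces C–H-acidic nitrile solvents, and the dioxolane denies 21 an internal carbonyl that would otherwise close a xanthene ring. Slow addition of 11 keeps the aryne concentration low while the phenoxide, which may rest reversibly as its CO2 adduct, stays in excess.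

Step 14
Reactants: 22 6-[2-(benzyloxy)-6-(1,3-dioxolan-2-yl)-4-methylphenoxy]-2-methoxy-3-[(1S)-3-methyl-1-(triisopropylsilyloxy)butyl]benzoic acid
Product: 23 6-[2-(1,3-dioxolan-2-yl)-6-hydroxy-4-methylphenoxy]-2-methoxy-3-[(1S)-3-methyl-1-(triisopropylsilyloxy)butyl]benzoic acid
Conditions: H2 (1 atm), Pd/C (10 wt% Pd), EtOAc, rt
Reagents that add atoms: none
Why: Catalytic hydrogenolysis cleaves a phenolic benzyl ether much faster than an aryl dioxolane or a benzylic silyl ether in a neutral aprotic solvent, and the aldehyde is still masked so it cannot be reduced.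

Step 15
Reactants: 23 6-[2-(1,3-dioxolan-2-yl)-6-hydroxy-4-methylphenoxy]-2-methoxy-3-[(1S)-3-methyl-1-(triisopropylsilyloxy)butyl]benzoic acid
Product: 25 tenellic acid B, via desilylated dioxolane acid 24 (not isolated)
Conditions: Bu4NF, THF, 0 °C → rt; then 1 M HCl to pH 2, rt
Reagents that add atoms: water, O
Why: Fluoride cleaves the Si–O bond with retention at the carbinol carbon, and the brief acidification that follows hydrolyses the aryl dioxolane under conditions expected to be too mild to ionise the benzylic alcohol, whose cation is disfavoured by the meta carboxyl group.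

Compound list
1 | 4-hydroxy-2-methoxybenzaldehyde | COc1cc(O)ccc1C=O | starting material
2 | 4-formyl-3-methoxyphenyl N,N-diethylcarbamate | CCN(CC)C(=O)Oc1ccc(C=O)c(OC)c1 | intermediate
3 | isobutylmagnesium bromide | CC(C)C[Mg]Br | starting material
4 | rac-4-(1-hydroxy-3-methylbutyl)-3-methoxyphenyl N,N-diethylcarbamate | CCN(CC)C(=O)Oc1ccc(C(O)CC(C)C)c(OC)c1 | intermediate
5 | 3-methoxy-4-(3-methylbutanoyl)phenyl N,N-diethylcarbamate | CCN(CC)C(=O)Oc1ccc(C(=O)CC(C)C)c(OC)c1 | intermediate
6 | 4-[(1S)-1-hydroxy-3-methylbutyl]-3-methoxyphenyl N,N-diethylcarbamate | COc1cc(OC(=O)N(CC)CC)ccc1[C@@H](O)CC(C)C | intermediate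
7 | 3-methoxy-4-[(1S)-3-methyl-1-(triisopropylsilyloxy)butyl]phenyl N,N-diethylcarbamate | COc1cc(OC(=O)N(CC)CC)ccc1[C@@H](O[Si](C(C)C)(C(C)C)C(C)C)CC(C)C | intermediate
8 | 2-lithio-3-methoxy-4-[(1S)-3-methyl-1-(triisopropylsilyloxy)butyl]phenyl N,N-diethylcarbamate | COc1c([Li])c(OC(=O)N(CC)CC)ccc1[C@@H](O[Si](C(C)C)(C(C)C)C(C)C)CC(C)C | intermediate
9 | 3-methoxy-4-[(1S)-3-methyl-1-(triisopropylsilyloxy)butyl]-2-(trimethylsilyl)phenyl N,N-diethylcarbamate | COc1c([Si](C)(C)C)c(OC(=O)N(CC)CC)ccc1[C@@H](O[Si](C(C)C)(C(C)C)C(C)C)CC(C)C | intermediate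
10 | 3-methoxy-4-[(1S)-3-methyl-1-(triisopropylsilyloxy)butyl]-2-(trimethylsilyl)phenol | COc1c([Si](C)(C)C)c(O)ccc1[C@@H](O[Si](C(C)C)(C(C)C)C(C)C)CC(C)C | intermediate
11 | 3-methoxy-4-[(1S)-3-methyl-1-(triisopropylsilyloxy)butyl]-2-(trimethylsilyl)phenyl trifluoromethanesulfonate | COc1c([C@@H](O[Si](C(C)C)(C(C)C)C(C)C)CC(C)C)ccc(OS(=O)(=O)C(F)(F)F)c1[Si](C)(C)C | intermediate
12 | 2-methoxy-4-methylphenol (creosol) | COc1cc(C)ccc1O | starting material
13 | 2-hydroxy-3-methoxy-5-methylbenzaldehyde | COc1cc(C)cc(C=O)c1O | intermediate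
14 | 2,3-dihydroxy-5-methylbenzaldehyde | Cc1cc(O)c(O)c(C=O)c1 | intermediate
15 | disodium 3-formyl-5-methylbenzene-1,2-diolate | Cc1cc([O-])c([O-])c(C=O)c1.[Na+].[Na+] | intermediate
16 | 3-(benzyloxy)-2-hydroxy-5-methylbenzaldehyde | Cc1cc(OCc2ccccc2)c(O)c(C=O)c1 | intermediate
17 | 2-(benzyloxy)-6-(1,3-dioxolan-2-yl)-4-methylphenol | Cc1cc(OCc2ccccc2)c(O)c(C2OCCO2)c1 | intermediate
18 | carbon dioxide | O=C=O | starting material
19 | potassium 2-(benzyloxy)-6-(1,3-dioxolan-2-yl)-4-methylphenoxide | Cc1cc(OCc2ccccc2)c([O-])c(C2OCCO2)c1.[K+] | intermediate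
20 | 3-methoxy-4-[(1S)-3-methyl-1-(triisopropylsilyloxy)butyl]benzyne (ring A with a C1≡C6 triple bond) | COC1=C([C@@H](O[Si](C(C)C)(C(C)C)C(C)C)CC(C)C)C=CC#C1 | intermediate
21 | potassium salt of the ring A C1 aryl anion of the diaryl ether (charge between the methoxy and aryloxy carbons) | COc1c([C@@H](O[Si](C(C)C)(C(C)C)C(C)C)CC(C)C)ccc(Oc2c(OCc3ccccc3)cc(C)cc2C2OCCO2)[c-]1.[K+] | intermediate
22 | 6-[2-(benzyloxy)-6-(1,3-dioxolan-2-yl)-4-methylphenoxy]-2-methoxy-3-[(1S)-3-methyl-1-(triisopropylsilyloxy)butyl]benzoic acid | COc1c([C@@H](O[Si](C(C)C)(C(C)C)C(C)C)CC(C)C)ccc(Oc2c(OCc3ccccc3)cc(C)cc2C2OCCO2)c1C(=O)O | intermediate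
23 | 6-[2-(1,3-dioxolan-2-yl)-6-hydroxy-4-methylphenoxy]-2-methoxy-3-[(1S)-3-methyl-1-(triisopropylsilyloxy)butyl]benzoic acid | COc1c([C@@H](O[Si](C(C)C)(C(C)C)C(C)C)CC(C)C)ccc(Oc2c(O)cc(C)cc2C2OCCO2)c1C(=O)O | intermediate
24 | 6-[2-(1,3-dioxolan-2-yl)-6-hydroxy-4-methylphenoxy]-3-[(1S)-1-hydroxy-3-methylbutyl]-2-methoxybenzoic acid | COc1c([C@@H](O)CC(C)C)ccc(Oc2c(O)cc(C)cc2C2OCCO2)c1C(=O)O | intermediate
25 | tenellic acid B, 6-(2-formyl-6-hydroxy-4-methylphenoxy)-3-[(1S)-1-hydroxy-3-methylbutyl]-2-methoxybenzoic acid | COc1c([C@@H](O)CC(C)C)ccc(Oc2c(O)cc(C)cc2C=O)c1C(=O)O | target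

Total step count: 15 (steps 1–8 for ring A, steps 9–12 for ring B, step 13 for the union, steps 14–15 for unmasking).
Longest linear sequence: 11 steps (steps 1–8, then 13, 14 and 15, from compound 1).

Steps most likely to fail

Step 13 (carries the label). The C1 carbanion may be protonated before CO2 reaches it, or the phenoxide may be held back as its CO2 adduct, so that ether formation and carboxylation fail to occur together. The fallback divides the union into two known operations; it sets out from 11 and 17 and returns to the route at 22. Treatment of 11 and 17 with CsF in MeCN at rt without CO2 should give, through aryne 20, the diaryl ether 2-[3-(benzyloxy)-2-{3-methoxy-4-[(1S)-3-methyl-1-(triisopropylsilyloxy)butyl]phenoxy}-5-methylphenyl]-1,3-dioxolane F1. This is the established fluoride-induced O-arylation of phenols by arynes, with the same methoxy control of regiochemistry and a C–H bond left at C1. Directed ortho-lithiation of F1 with n-BuLi/TMEDA in THF (−78 → 0 °C) should then take place at C1, the only ring carbon flanked by two ether oxygens, to give the C1-lithio diaryl ether F2. Quenching F2 with CO2 and work-up with aq. NH4Cl should deliver 22.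

Step 6. Metalation may be misdirected to the other ortho carbon of the carbamate, or slowed, because the bulky silyloxyalkyl group turns the methoxy methyl over the target C–H bond. The fallback forms the C–Si bond before the side chain exists; it sets out from 2 and returns at 9. Acetalisation of 2 (ethylene glycol, p-TsOH, toluene, Dean–Stark) should give 4-(1,3-dioxolan-2-yl)-3-methoxyphenyl N,N-diethylcarbamate F3. Metalation with s-BuLi/TMEDA at −78 °C, now next to a small acetal, should give 4-(1,3-dioxolan-2-yl)-2-lithio-3-methoxyphenyl N,N-diethylcarbamate F4, which TMSCl converts into 4-(1,3-dioxolan-2-yl)-3-methoxy-2-(trimethylsilyl)phenyl N,N-diethylcarbamate F5. Mild hydrolysis (pyridinium p-toluenesulfonate, wet acetone) should release 4-formyl-3-methoxy-2-(trimethylsilyl)phenyl N,N-diethylcarbamate F6. The chemistry of steps 2–5 is then repeated in the silylated series: addition of 3 gives rac-4-(1-hydroxy-3-methylbutyl)-3-methoxy-2-(trimethylsilyl)phenyl N,N-diethylcarbamate F7, Dess–Martin oxidation gives 3-methoxy-4-(3-methylbutanoyl)-2-(trimethylsilyl)phenyl N,N-diethylcarbamate F8, reduction with the (R)-oxazaborolidine and BH3·SMe2 gives 4-[(1S)-1-hydroxy-3-methylbutyl]-3-methoxy-2-(trimethylsilyl)phenyl N,N-diethylcarbamate F9, and silylation with TIPSOTf/2,6-lutidine gives 9.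

Step 15. The free, electron-rich benzylic alcohol may ionise during the acid stage (loss of configuration or elimination), or desilylation of the hindered ether may stall under basic fluoride. The fallback reverses the order so that the carbinol stays silylated while acid is present; it sets out from 23 and returns at 25. Hydrolysis of the dioxolane of 23 (pyridinium p-toluenesulfonate, acetone/H2O, 40 °C) should give 6-(2-formyl-6-hydroxy-4-methylphenoxy)-2-methoxy-3-[(1S)-3-methyl-1-(triisopropylsilyloxy)butyl]benzoic acid F10. The silyl ether of F10 is then cleaved last with buffered HF·pyridine in THF/pyridine (0 °C → rt) to give 25.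

Further compounds
F1 | step 13 | 2-[3-(benzyloxy)-2-{3-methoxy-4-[(1S)-3-methyl-1-(triisopropylsilyloxy)butyl]phenoxy}-5-methylphenyl]-1,3-dioxolane | COc1cc(Oc2c(OCc3ccccc3)cc(C)cc2C2OCCO2)ccc1[C@@H](O[Si](C(C)C)(C(C)C)C(C)C)CC(C)C
F2 | step 13 | C1-lithio diaryl ether (F1 lithiated on ring A between the methoxy and aryloxy carbons) | COc1c([Li])c(Oc2c(OCc3ccccc3)cc(C)cc2C2OCCO2)ccc1[C@@H](O[Si](C(C)C)(C(C)C)C(C)C)CC(C)C
F3 | step 6 | 4-(1,3-dioxolan-2-yl)-3-methoxyphenyl N,N-diethylcarbamate | CCN(CC)C(=O)Oc1ccc(C2OCCO2)c(OC)c1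
F4 | step 6 | 4-(1,3-dioxolan-2-yl)-2-lithio-3-methoxyphenyl N,N-diethylcarbamate | COc1c([Li])c(OC(=O)N(CC)CC)ccc1C1OCCO1
F5 | step 6 | 4-(1,3-dioxolan-2-yl)-3-methoxy-2-(trimethylsilyl)phenyl N,N-diethylcarbamate | COc1c([Si](C)(C)C)c(OC(=O)N(CC)CC)ccc1C1OCCO1
F6 | step 6 | 4-formyl-3-methoxy-2-(trimethylsilyl)phenyl N,N-diethylcarbamate | COc1c([Si](C)(C)C)c(OC(=O)N(CC)CC)ccc1C=O
F7 | step 6 | rac-4-(1-hydroxy-3-methylbutyl)-3-methoxy-2-(trimethylsilyl)phenyl N,N-diethylcarbamate | COc1c([Si](C)(C)C)c(OC(=O)N(CC)CC)ccc1C(O)CC(C)C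
F8 | step 6 | 3-methoxy-4-(3-methylbutanoyl)-2-(trimethylsilyl)phenyl N,N-diethylcarbamate | COc1c([Si](C)(C)C)c(OC(=O)N(CC)CC)ccc1C(=O)CC(C)C
F9 | step 6 | 4-[(1S)-1-hydroxy-3-methylbutyl]-3-methoxy-2-(trimethylsilyl)phenyl N,N-diethylcarbamate | COc1c([Si](C)(C)C)c(OC(=O)N(CC)CC)ccc1[C@@H](O)CC(C)C
F10 | step 15 | 6-(2-formyl-6-hydroxy-4-methylphenoxy)-2-methoxy-3-[(1S)-3-methyl-1-(triisopropylsilyloxy)butyl]benzoic acid | COc1c([C@@H](O[Si](C(C)C)(C(C)C)C(C)C)CC(C)C)ccc(Oc2c(O)cc(C)cc2C=O)c1C(=O)O
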